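The data are calculated from invented constants, noise included.

With time the birch run stops climbing: it reads 19.6% at 4.00 h and 19.3% at 5.00 h.

| flask | starting material | protic impurity | remark | time |
|---|---|---|---|---|
| elm | 0.050 M | 0.010 M | run made earlier |  |
| cedar | 0.025 M | 0.010 M | run made earlier |  |
| birch | 0.038 M | 0.010 M | run made earlier |  |
| Sunday's | 0.050 M (fed, over 4.00 h) | 0.0100 M | all but starting material at the start; starting material goes in evenly over 4.00 h, the run ends at 4.0 h | 4.0 h |
| Wednesday's | 0.050 M | 0.0100 M | a single well-mixed tank run continuously and read at steady state, 4.0 h in it on average |  |
| Tuesday's | 0.050 M | 0.0100 M | everything together in a closed stirred flask, run for 4.0 h | 4.0 h |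

| run | time / h | target / % |
|---|---|---|
| elm | 0.200 | 6.0 |
| elm | 0.417 | 11.8 |
| elm | 1.00 | 18.7 |
| elm | 2.50 | 24.5 |
| cedar | 0.417 | 5.0 |
| cedar | 0.833 | 8.3 |
| cedar | 2.00 | 11.1 |
| cedar | 5.00 | 10.5 |
| birch | 1.33 | 17.3 |
| birch | 2.50 | 18.7 |
| birch | 4.00 | 19.6 |
| birch | 5.00 | 19.3 |

(each reading ± 1 percentage point)

- percent here means starting material units held: one target counts as two
- the stated concentrations are those of everything mixed, before any reaction; amounts are the same in each set-up
- the numbers in the tables scatter with a standard deviation of 1 percentage point
- the feed brings no volume worth counting
- the earlier runs were made in a closed, stirred flask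

* the set-up with the highest amount of target at the outlet or at the end, in percent of the starting material put in ("none" if the first two lie within 2 percentage points) (Sunday's / Wednesday's / Tuesday's / none)
* amount of target at the outlet or at the end, in percent of the starting material put in, Sunday's
* amount of target at the outlet or at the end, in percent of the starting material put in, Wednesday's
* amount of target at the outlet or at the end, in percent of the starting material put in, Tuesday's

Here is the reckoning behind a quick number. Assume that the protic impurity takes its own charge of starting material, one for one. Let y be the fraction of the charge held as target, a the fraction still free, and c the charge. The last readings then give y/(2ca²) as 7.95 M⁻¹ for elm, 8.57 M⁻¹ for cedar and 8.59 M⁻¹ for birch, although elm has twice cedar's charge. Their mean, 8.37 M⁻¹, is the plateau ratio, an apparent equilibrium constant.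

For Tuesday's, which has elm's charges, the impurity takes 20.0%. The ratio then shares the rest as 54.8% free and 25.2% target. Free starting material and target draw level at a charge of 0.129 M. Tuesday's charge of 0.050 M is less than that, so free starting material is reckoned to stay ahead at its plateau. The ratio reckons a plateau, so it gives no figure here for Sunday's or Wednesday's.

Your forecast is 16% for Sunday's, 13.5% for Wednesday's and 26.5% for Tuesday's; the figure for Tuesday's stands above the 25.2% reckoned here. Its ground is “High concentration wins, so batch is best”.

The flasks give 16.4% for Sunday's, 21.1% for Wednesday's and 25.4% for Tuesday's, so Tuesday's is best. Wednesday's stands above the forecast's top of 18%.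

    2 starting material ⇌ target (K = 9.80 M⁻¹, k = 0.0800 M⁻¹ min⁻¹)
    starting material + protic impurity → quenched substrate (k = 2.00 M⁻¹ min⁻¹)
    target ⇌ isomer of the product (K = 0.790, k = 4.90 × 10⁻⁴ min⁻¹)

The neighbour is Tuesday's recipe with 0.20 M of starting material, which is above the reckoned crossing. The plateau ratio shares that flask as 40.4% free and 54.6% target. The neighbour flask ends with 36.9% starting material and 52.7% target. With the other charges and the time of Tuesday's recipe held, the two end with equal shares at a charge of 0.120 M.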